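**Assumption:** cembrane numbering is used for the ring (C1 carries the isopropenyl group, C10 the ester, C13 the free hydroxyl), so the target is (1S,3Z,7E,10R,11E,13S) with a (2R,3S)-3-hydroxy-2-methylbutanoyl group.

## Retrosynthetic overview

1. Target ← desilylation ← C10 ester: the C10–O bond, the C10 centre and the 11E olefin come from a palladium-catalysed 1,3-transposing acyloxylation of a macrocyclic tertiary C12 carbonate with the side-chain acid (stereo-relay C13 → C12 → C10).
2. The only ring (the 14-membered carbocycle) is closed last, by ring-closing alkyne metathesis at C10≡C11, followed by trans-reduction to the 10E alkene.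
3. Open chain ← Negishi coupling C6–C7 with an (E)-iodoalkene, after the key Still [2,3]-Wittig rearrangement has forged C5–C6 and the (Z)-C3=C4 olefin.
4. C1 and C13 (with C1–C3, C12–C14 and the isopropenyl group) ← oxidative cleavage of the epoxide of cis-carveol from (S)-carvone; C12 ← Felkin addition of a propynyl group next to C13.
5. Side chain ← ethyl (R)-3-hydroxybutanoate by Fráter–Seebach methylation and Mitsunobu inversion.

## Route

**Step 1**
Reactants: 1 prop-2-yn-1-ol
Product: 3 (E)-3-iodo-2-methylprop-2-en-1-ol, via alkenylalane 2 (not isolated)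
Conditions: AlMe3 (3 equiv), Cp2ZrCl2 (0.25 equiv), CH2Cl2, 0 °C to rt; then I2, THF, −30 °C
Reagents that add atoms: trimethylaluminium, C[Al](C)C; iodine, II
Why: Negishi zirconium-catalysed carboalumination adds methyl and aluminium syn across the alkyne (methyl to the internal carbon), and iodinolysis with retention gives the (E)-iodoalkene that becomes the 7E olefin.

**Step 2**
Reactants: 3 (E)-3-iodo-2-methylprop-2-en-1-ol
Product: 4 (E)-3-bromo-1-iodo-2-methylprop-1-ene
Conditions: CBr4, PPh3, CH2Cl2, 0 °C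
Reagents that add atoms: carbon tetrabromide, BrC(Br)(Br)Br
Why: Appel bromination of the primary allylic alcohol is an SN2 displacement that leaves the alkenyl iodide and its geometry untouched.

**Step 3**
Reactants: 4 (E)-3-bromo-1-iodo-2-methylprop-1-ene
Product: 5 (E)-1-iodo-2-methylhex-1-en-4-yne
Conditions: CH3C≡CMgBr (1.2 equiv), CuBr·SMe2 (5 mol%), THF, −20 to 0 °C
Reagents that add atoms: prop-1-ynylmagnesium bromide, CC#C[Mg]Br
Why: copper-catalysed SN2 coupling of the alkynyl Grignard reagent with the primary allylic bromide gives the skipped enyne while the alkenyl iodide stays inert.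

**Step 4**
Reactants: 6 ethyl (R)-3-hydroxybutanoate
Product: 8 ethyl (2R,3R)-3-hydroxy-2-methylbutanoate, via dilithio alkoxide enolate 7 (not isolated)
Conditions: LiN(i-Pr)2 (2.2 equiv), THF, −50 to −20 °C; then CH3I, DMPU, −78 to 0 °C
Reagents that add atoms: iodomethane, CI
Why: Fráter–Seebach alkylation, in which the chelated dianion is methylated on the face away from the C3 methyl group, so the bought C3 centre sets C2 anti (about 95:5).

**Step 5**
Reactants: 8 ethyl (2R,3R)-3-hydroxy-2-methylbutanoate
Product: 9 ethyl (2R,3S)-2-methyl-3-(4-nitrobenzoyloxy)butanoate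
Conditions: 4-O2NC6H4CO2H, PPh3, DIAD, THF, 0 °C to rt
Reagents that add atoms: 4-nitrobenzoic acid, OC(=O)c1ccc(cc1)[N+](=O)[O-]
Why: Mitsunobu esterification displaces the activated secondary hydroxyl by SN2 with inversion, turning the anti (3R) alcohol into the required syn (3S) arrangement.

**Step 6**
Reactants: 9 ethyl (2R,3S)-2-methyl-3-(4-nitrobenzoyloxy)butanoate
Product: 10 (2R,3S)-3-hydroxy-2-methylbutanoic acid
Conditions: LiOH (3 equiv), THF/H2O, 0 °C to rt; then aq. HCl to pH 2
Reagents that add atoms: water, O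
Why: saponification cleaves both esters at the acyl carbon, so neither stereocentre is touched, and the cold dilute base avoids C2 epimerisation and β-elimination.

**Step 7**
Reactants: 11 (S)-(+)-carvone
Product: 12 (1S,5S)-cis-carveol
Conditions: NaBH4, CeCl3·7H2O, MeOH, −20 °C
Reagents that add atoms: none
Why: Luche 1,2-reduction delivers hydride axially to the half-chair with the isopropenyl group equatorial, giving the cis alcohol (>95:5), so the bought centre (future C1) sets the future C13 as S.

**Step 8**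
Reactants: 12 (1S,5S)-cis-carveol
Product: 13 cis-carveol 2,3-epoxide (oxirane syn to the hydroxyl)
Conditions: VO(acac)2 (2 mol%), t-BuOOH (1.3 equiv), CH2Cl2, 0 °C to rt
Reagents that add atoms: tert-butyl hydroperoxide, CC(C)(C)OO
Why: hydroxyl-directed vanadium-catalysed epoxidation oxidises only the allylic-alcohol olefin, syn to OH, and spares the isopropenyl group; the two oxirane centres are sacrificial.

**Step 9**
Reactants: 13 cis-carveol 2,3-epoxide
Product: 14 tert-butyldimethylsilyl ether of 13
Conditions: TBSCl, imidazole, DMAP (cat.), DMF, rt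
Reagents that add atoms: tert-butyldimethylsilyl chloride, CC(C)(C)[Si](C)(C)Cl
Why: standard silylation that prevents over-cleavage of an α-hydroxy ketone in the next step and later serves as the non-chelating α-substituent.

**Step 10**
Reactants: 14 tert-butyldimethylsilyl ether of 13
Product: 15 (3R,5S)-5-(tert-butyldimethylsilyloxy)-6-oxo-3-(prop-1-en-2-yl)heptanal
Conditions: H5IO6 (1.3 equiv), THF/Et2O, 0 °C to rt
Reagents that add atoms: orthoperiodic acid, OI(O)(O)(O)(O)=O
Why: periodic acid opens the epoxide and cleaves the resulting glycol in one operation (oxidative epoxide cleavage), unveiling aldehyde C3 and methyl ketone C12 without touching C1 or C13.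

**Step 11**
Reactants: 15 keto aldehyde
Product: 16 hydroxy ketone CH3CO–CH(OTBS)–CH2–CH(isopropenyl)–CH2–CH(OH)–C(CH3)=CH2 (both C3 epimers)
Conditions: CH2=C(CH3)Br (3 equiv), CrCl2 (6 equiv), NiCl2 (1 mol%), DMF, rt
Reagents that add atoms: 2-bromopropene, CC(Br)=C
Why: Nozaki–Hiyama–Kishi alkenylation, whose organochromium reagent adds to the aldehyde but not to the hindered methyl ketone; the new C3 carbinol forms as both epimers, which does not matter because it is destroyed in step 14.

**Step 12**
Reactants: 16 hydroxy ketone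
Product: 17 diol in which the ketone has become C(CH3)(OH)–C≡C–CH3 with C12 R
Conditions: CH3C≡CMgBr (3.5 equiv), THF, −78 to −20 °C
Reagents that add atoms: prop-1-ynylmagnesium bromide, CC#C[Mg]Br
Why: Grignard 1,2-addition in which the non-chelating silyl ether makes the alkynyl group attack anti to the C13–O bond (polar Felkin–Anh), setting C12 as R from C13 (expected about 6:1; the 12S epimer is removed after step 14).

**Step 13**
Reactants: 17 diol
Product: 18 tributylstannylmethyl ether of the C3 hydroxyl of 17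
Conditions: KH (2.2 equiv), 18-crown-6 (cat.), THF, 0 °C; then ICH2SnBu3 (1.05 equiv)
Reagents that add atoms: tributyl(iodomethyl)stannane, CCCC[Sn](CCCC)(CCCC)CI
Why: Williamson etherification in which only the secondary allylic alkoxide is alkylated, the tertiary propargylic alkoxide next to the silyloxy group being too hindered.

**Step 14**
Reactants: 18 stannylmethyl ether
Product: 20 (Z)-homoallylic alcohol with C3=C4 Z and C6 as CH2OH, via lithiomethyl ether 19 (not isolated)
Conditions: n-BuLi (2.3 equiv), THF, −78 °C, 30 min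
Reagents that add atoms: none
Why: Still–Wittig [2,3]-sigmatropic rearrangement: tin–lithium exchange gives the α-alkoxymethyllithium, which adds suprafacially to the isopropenyl terminus through an envelope transition state with the C3 substituent pseudo-axial (away from the 2-methyl group), forging C5–C6 and giving the (Z)-trisubstituted olefin (≥95:5) from either C3 epimer.

**Step 15**
Reactants: 20 (Z)-homoallylic alcohol
Product: 21 primary iodide (C6–I) of 20
Conditions: I2, PPh3, imidazole, CH2Cl2, 0 °C
Reagents that add atoms: iodine, II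
Why: Appel-type iodination converts only the primary alcohol because the tertiary propargylic alcohol does not react under these conditions.

**Step 16**
Reactants: 21 primary iodide; 5 (E)-1-iodo-2-methylhex-1-en-4-yne
Product: 23 open-chain diyne (C6–C7 joined; 3Z,7E; methyl-capped alkynes at C10 and C11), via alkylzinc chloride 22 (not isolated)
Conditions: ZnCl2 (1.2 equiv), then t-BuLi (3.1 equiv), Et2O, −78 °C to rt; then 5 (1.2 equiv), Pd(PPh3)4 (5 mol%), THF, rt
Reagents that add atoms: none
Why: Negishi sp3–sp2 cross-coupling: iodine–lithium exchange with transmetalation to zinc gives an alkylzinc that couples with the alkenyl iodide with retention of the (E) geometry.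

**Step 17**
Reactants: 23 open-chain diyne
Product: 24 (1S,3Z,7E,12R,13S)-13-(tert-butyldimethylsilyloxy)cembra-3,7,15-trien-10-yn-12-ol
Conditions: Mo(≡CC6H4OMe-4)(OSiPh3)3 (5 mol%), 5 Å MS, toluene (2 mM), 80 °C
Reagents that add atoms: none
Why: ring-closing alkyne metathesis of the two methyl-capped alkynes, driven by removal of but-2-yne on the sieves, closes the 14-membered ring at C10≡C11 without touching any olefin.

**Step 18**
Reactants: 24 cycloalkyne
Product: 25 (1S,3Z,7E,10E,12R,13S)-13-(tert-butyldimethylsilyloxy)cembra-3,7,10,15-tetraen-12-ol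
Conditions: NaAlH2(OCH2CH2OMe)2 (3 equiv), THF, 0 °C to rt; aq. Rochelle salt
Reagents that add atoms: none
Why: hydroxyl-directed trans-hydroalumination of the propargylic alcohol and protonolysis give only the (E)-C10=C11 alkene.

**Step 19**
Reactants: 25 tertiary allylic alcohol
Product: 26 12-O-methoxycarbonyl derivative (tertiary allylic methyl carbonate) of 25
Conditions: LiN(SiMe3)2 (1.3 equiv), THF, −78 °C; then ClCO2Me (1.5 equiv), −78 to 0 °C
Reagents that add atoms: methyl chloroformate, COC(Cl)=O
Why: acylation of the lithium alkoxide turns the tertiary allylic oxygen into a leaving group for π-allyl formation.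

**Step 20**
Reactants: 26 tertiary allylic carbonate; 10 (2R,3S)-3-hydroxy-2-methylbutanoic acid
Product: 27 (1S,3Z,7E,10R,11E,13S)-13-(tert-butyldimethylsilyloxy)cembra-3,7,11,15-tetraen-10-yl (2R,3S)-3-hydroxy-2-methylbutanoate
Conditions: Pd2(dba)3 (2.5 mol%), PPh3 (12 mol%), 10 (1.5 equiv), THF, rt
Reagents that add atoms: none
Why: Tsuji–Trost allylic substitution: zerovalent palladium ionises the carbonate anti to the leaving group with the bulky C13 branch syn on the π-allyl, and the carboxylate (formed by the released methoxide) attacks the less hindered C10 terminus anti to palladium, so C12 (R) is relayed with overall retention to C10 (R) and the C11=C12 olefin forms E.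

**Step 21**
Reactants: 27 silyl-protected ester
Product: 28 (1S,3Z,7E,10R,11E,13S)-13-hydroxycembra-3,7,11,15-tetraen-10-yl (2R,3S)-3-hydroxy-2-methylbutanoate (target)
Conditions: HF·pyridine, pyridine/THF, 0 °C to rt
Reagents that add atoms: none
Why: buffered fluoride desilylation frees the C13 hydroxyl while sparing the allylic ester and the β-hydroxy ester.

## Compound list

1 | prop-2-yn-1-ol | C#CCO | starting material
2 | (E)-alkenylalane Me2Al–CH=C(CH3)–CH2–OAlMe2 | C[Al](C)/C=C(\C)CO[Al](C)C | intermediate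
3 | (E)-3-iodo-2-methylprop-2-en-1-ol | I/C=C(\C)CO | intermediate
4 | (E)-3-bromo-1-iodo-2-methylprop-1-ene | I/C=C(\C)CBr | intermediate
5 | (E)-1-iodo-2-methylhex-1-en-4-yne | I/C=C(\C)CC#CC | intermediate
6 | ethyl (R)-3-hydroxybutanoate | CCOC(=O)C[C@@H](C)O | starting material
7 | dilithio alkoxide enolate of 6 | CCOC(O[Li])=C[C@@H](C)O[Li] | intermediate
8 | ethyl (2R,3R)-3-hydroxy-2-methylbutanoate | CCOC(=O)[C@H](C)[C@@H](C)O | intermediate
9 | ethyl (2R,3S)-2-methyl-3-(4-nitrobenzoyloxy)butanoate | CCOC(=O)[C@H](C)[C@H](C)OC(=O)c1ccc(cc1)[N+](=O)[O-] | intermediate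
10 | (2R,3S)-3-hydroxy-2-methylbutanoic acid | OC(=O)[C@H](C)[C@H](C)O | intermediate
11 | (S)-(+)-carvone | CC1=CC[C@@H](CC1=O)C(C)=C | starting material
12 | (1S,5S)-cis-carveol | CC1=CC[C@@H](C[C@@H]1O)C(C)=C | intermediate
13 | cis-carveol 2,3-epoxide, oxirane syn to the hydroxyl | C[C@@]12O[C@@H]1C[C@@H](C[C@@H]2O)C(C)=C | intermediate
14 | tert-butyldimethylsilyl ether of 13 | C[C@@]12O[C@@H]1C[C@@H](C[C@@H]2O[Si](C)(C)C(C)(C)C)C(C)=C | intermediate
15 | (3R,5S)-5-(tert-butyldimethylsilyloxy)-6-oxo-3-(prop-1-en-2-yl)heptanal | C=C(C)[C@H](C[C@H](O[Si](C)(C)C(C)(C)C)C(C)=O)CC=O | intermediate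
16 | hydroxy ketone from isopropenyl addition to the aldehyde of 15 (both C3 epimers) | C=C(C)[C@H](C[C@H](O[Si](C)(C)C(C)(C)C)C(C)=O)CC(O)C(C)=C | intermediate
17 | diol with C12 as (R)-C(CH3)(OH)–C≡C–CH3 (both C3 epimers) | C=C(C)[C@H](C[C@H](O[Si](C)(C)C(C)(C)C)[C@](C)(O)C#CC)CC(O)C(C)=C | intermediate
18 | tributylstannylmethyl ether of the C3 hydroxyl of 17 | C=C(C)[C@H](C[C@H](O[Si](C)(C)C(C)(C)C)[C@](C)(O)C#CC)CC(OC[Sn](CCCC)(CCCC)CCCC)C(C)=C | intermediate
19 | lithiomethyl ether (lithium alkoxide at C12) | C=C(C)[C@H](C[C@H](O[Si](C)(C)C(C)(C)C)[C@](C)(O[Li])C#CC)CC(OC[Li])C(C)=C | intermediate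
20 | (Z)-homoallylic alcohol (C3=C4 Z, C6 CH2OH, C12 R, C13 S, C1 S) | C=C(C)[C@H](C[C@H](O[Si](C)(C)C(C)(C)C)[C@](C)(O)C#CC)C/C=C(/C)CCO | intermediate
21 | primary iodide of 20 | C=C(C)[C@H](C[C@H](O[Si](C)(C)C(C)(C)C)[C@](C)(O)C#CC)C/C=C(/C)CCI | intermediate
22 | alkylzinc chloride from 21 (lithium alkoxide at C12) | C=C(C)[C@H](C[C@H](O[Si](C)(C)C(C)(C)C)[C@](C)(O[Li])C#CC)C/C=C(/C)CC[Zn]Cl | intermediate
23 | open-chain (3Z,7E)-diyne | C=C(C)[C@H](C[C@H](O[Si](C)(C)C(C)(C)C)[C@](C)(O)C#CC)C/C=C(/C)CC/C=C(\C)CC#CC | intermediate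
24 | (1S,3Z,7E,12R,13S)-13-(tert-butyldimethylsilyloxy)cembra-3,7,15-trien-10-yn-12-ol | C=C(C)[C@H]1C/C=C(/C)CC/C=C(\C)CC#C[C@@](C)(O)[C@@H](O[Si](C)(C)C(C)(C)C)C1 | intermediate
25 | (1S,3Z,7E,10E,12R,13S)-13-(tert-butyldimethylsilyloxy)cembra-3,7,10,15-tetraen-12-ol | C=C(C)[C@H]1C/C=C(/C)CC/C=C(\C)C/C=C/[C@@](C)(O)[C@@H](O[Si](C)(C)C(C)(C)C)C1 | intermediate
26 | 12-O-methoxycarbonyl derivative of 25 | C=C(C)[C@H]1C/C=C(/C)CC/C=C(\C)C/C=C/[C@@](C)(OC(=O)OC)[C@@H](O[Si](C)(C)C(C)(C)C)C1 | intermediate
27 | (1S,3Z,7E,10R,11E,13S)-13-(tert-butyldimethylsilyloxy)cembra-3,7,11,15-tetraen-10-yl (2R,3S)-3-hydroxy-2-methylbutanoate | C=C(C)[C@H]1C/C=C(/C)CC/C=C(\C)C[C@@H](OC(=O)[C@H](C)[C@H](C)O)/C=C(\C)[C@@H](O[Si](C)(C)C(C)(C)C)C1 | intermediate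
28 | (1S,3Z,7E,10R,11E,13S)-13-hydroxycembra-3,7,11,15-tetraen-10-yl (2R,3S)-3-hydroxy-2-methylbutanoate | C=C(C)[C@H]1C/C=C(/C)CC/C=C(\C)C[C@@H](OC(=O)[C@H](C)[C@H](C)O)/C=C(\C)[C@@H](O)C1 | target

## Step count and risks

Total step count: 21 (3 for the iodoenyne 5, 3 for the acid 10, 15 on the main line).
Longest linear sequence: 15 steps (11 to 28, steps 7–21).

**Step 13 (selective stannylmethylation before the rearrangement).** If the tertiary alkoxide competes or the silyl group migrates, the ether needed for step 14 is lost. The fallback sets out from 15. The aldehyde is masked in the flask as its lithium N,O-dimethylhydroxylamide adduct, prop-1-ynyllithium is added to the ketone, and the tertiary alkoxide is trapped with Me3SiCl before aqueous release of the aldehyde. This gives the 12-O-trimethylsilyl aldehyde F1. Nozaki–Hiyama–Kishi isopropenylation gives the mono-alcohol F2, whose single hydroxyl is alkylated (KH, ICH2SnBu3) to the stannylmethyl ether F3. The same Still–Wittig rearrangement gives the silylated homoallylic alcohol F4, and K2CO3 in MeOH removes the trimethylsilyl group to return to the route at 20.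

**Step 17 (alkyne metathesis next to a free, hindered tertiary propargylic alcohol).** The free hydroxyl can deactivate the molybdenum alkylidyne. The fallback sets out from 23. The alcohol is capped (Me3SiOTf, 2,6-lutidine) as the trimethylsilyl ether F5 and the ring is closed on the capped substrate to the silylated cycloalkyne F6. K2CO3 in MeOH then releases the carbinol and the route is rejoined at 24.

**Step 20 (allylic acyloxylation).** Attack at the tertiary terminus, β-hydride elimination towards C9, or erosion of the relay through π-allyl equilibration could intervene. The fallback sets out from 25 and uses a second sigmatropic step. O3ReOSiPh3 (2 mol%, Et2O, −50 °C) induces the chair-like [3,3] shift of the allylic perrhenate and gives the transposed (10R,11E)-allylic alcohol F7. Separately, acid 10 is silylated on both oxygens to the silyl ester F8, and the ester is cleaved (K2CO3, MeOH/H2O) to the silyl ether acid F9. Carbodiimide esterification (EDC, DMAP) of F7 with F9 gives the bis-silyl ester F10, and HF·pyridine removes both silyl groups to arrive at 28.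

## Further compounds

F1 | step 13 | 12-O-trimethylsilyl aldehyde: 15 with the ketone converted into (R)-C(CH3)(OSiMe3)–C≡C–CH3 | C=C(C)[C@H](C[C@H](O[Si](C)(C)C(C)(C)C)[C@](C)(O[Si](C)(C)C)C#CC)CC=O
F2 | step 13 | isopropenyl carbinol from F1 (both C3 epimers) | C=C(C)[C@H](C[C@H](O[Si](C)(C)C(C)(C)C)[C@](C)(O[Si](C)(C)C)C#CC)CC(O)C(C)=C
F3 | step 13 | tributylstannylmethyl ether of F2 | C=C(C)[C@H](C[C@H](O[Si](C)(C)C(C)(C)C)[C@](C)(O[Si](C)(C)C)C#CC)CC(OC[Sn](CCCC)(CCCC)CCCC)C(C)=C
F4 | step 13 | 12-O-trimethylsilyl ether of 20 | C=C(C)[C@H](C[C@H](O[Si](C)(C)C(C)(C)C)[C@](C)(O[Si](C)(C)C)C#CC)C/C=C(/C)CCO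
F5 | step 17 | 12-O-trimethylsilyl ether of 23 | C=C(C)[C@H](C[C@H](O[Si](C)(C)C(C)(C)C)[C@](C)(O[Si](C)(C)C)C#CC)C/C=C(/C)CC/C=C(\C)CC#CC
F6 | step 17 | 12-O-trimethylsilyl ether of 24 | C=C(C)[C@H]1C/C=C(/C)CC/C=C(\C)CC#C[C@@](C)(O[Si](C)(C)C)[C@@H](O[Si](C)(C)C(C)(C)C)C1
F7 | step 20 | (1S,3Z,7E,10R,11E,13S)-13-(tert-butyldimethylsilyloxy)cembra-3,7,11,15-tetraen-10-ol | C=C(C)[C@H]1C/C=C(/C)CC/C=C(\C)C[C@@H](O)/C=C(\C)[C@@H](O[Si](C)(C)C(C)(C)C)C1
F8 | step 20 | tert-butyldimethylsilyl (2R,3S)-3-(tert-butyldimethylsilyloxy)-2-methylbutanoate | CC(C)(C)[Si](C)(C)OC(=O)[C@H](C)[C@H](C)O[Si](C)(C)C(C)(C)C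
F9 | step 20 | (2R,3S)-3-(tert-butyldimethylsilyloxy)-2-methylbutanoic acid | OC(=O)[C@H](C)[C@H](C)O[Si](C)(C)C(C)(C)C
F10 | step 20 | bis(tert-butyldimethylsilyl) ether of 28 (at O13 and at the side-chain hydroxyl) | C=C(C)[C@H]1C/C=C(/C)CC/C=C(\C)C[C@@H](OC(=O)[C@H](C)[C@H](C)O[Si](C)(C)C(C)(C)C)/C=C(\C)[C@@H](O[Si](C)(C)C(C)(C)C)C1
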